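**Plan**

Numbering: ring A = arene C4a–C5(OH)–C6–C7–C8(CO2H)–C8a. Ring B = C1(side chain)–C2–C3–C4(CH3). Side chain = C11(H)(CH3)–C12–C13–C14–C15(H)(CH3)–C16H2–O-acyl.
Cuts: acyl–O at C16; C8–CO2H (back to C8–Cl); C4–CH3 and C4–C4a (ring B opened to a C4 acetal); C11–CH3 (back to C11–B); then, in one event, C11–C12 and C1–C8a.
Enabling feature: C1 carries ring A (through C8a) and its neighbour C11 carries the C12 chain. The C1–C11 pair is therefore the retron of an anti aryl/alkyl addition across an (E)-C1=C11 alkenylboronate, and the C11 methyl group marks where boron sat.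
Forward: the chain iodide (C12–C16), the alkenyl-B(mac) (C11, C1–C4) and the ring A triflate are merged by a palladium-induced 1,2-metallate shift. B then becomes CH3, ring B closes at C4a (C8–Cl blocks the para site), C4 is methylated, Cl becomes CO2H, and C16–OH is acylated last.
Stereochemistry: C15 comes from an Evans allylation. C1 and C11 come from alkene geometry (relative) and the chiral bisphosphine (absolute) in the key step. C4 comes from C1, by axial capture of the C4 benzylic cation opposite the side chain that the peri C8–Cl holds pseudoaxial (trans-1,4).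

Key step: step 9

Assumption: the ligand antipode named in step 9 is assigned to the (1S,11S) series by analogy with related couplings; if the sense is the reverse, the equally available mirror-image ligand is used with no other change. (mac = cis-1,2-dimethylacenaphthene-1,2-diolate on boron.)

**Step 1**
Reactants: 1 (4S)-4-benzyl-3-propanoyl-1,3-oxazolidin-2-one; 2 allyl iodide
Product: 4 (4S)-4-benzyl-3-[(2R)-2-methylpent-4-enoyl]-1,3-oxazolidin-2-one, via sodium enolate 3 (not isolated)
Conditions: NaHMDS, THF, −78 °C; then 2, −78 → −40 °C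
Reagents that add atoms: none
Why: Evans asymmetric alkylation: the chelated (Z)-enolate 3 is shielded on one face by the C4 benzyl group of the auxiliary, so allyl iodide should enter from the open face and set C15 as (R).

**Step 2**
Reactants: 4 (4S)-4-benzyl-3-[(2R)-2-methylpent-4-enoyl]-1,3-oxazolidin-2-one
Product: 5 (2R)-2-methylpent-4-en-1-ol
Conditions: LiBH4, H2O (1 equiv), Et2O, 0 °C
Reagents that add atoms: none
Why: Reductive cleavage of an N-acyl oxazolidinone: borohydride attacks the more electrophilic exocyclic carbonyl group, which should free the primary alcohol without loss of the α-stereocentre and without touching the alkene.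

**Step 3**
Reactants: 5 (2R)-2-methylpent-4-en-1-ol
Product: 6 tert-butyl(dimethyl){[(2R)-2-methylpent-4-en-1-yl]oxy}silane
Conditions: TBSCl, imidazole, CH2Cl2, 0 °C → rt
Reagents that add atoms: tert-butyldimethylsilyl chloride, CC(C)(C)[Si](C)(C)Cl
Why: Standard silylation of a primary alcohol, chosen because the TBS ether withstands alkyllithiums, palladium, Lewis acid at low temperature and LiDBB, and falls to dilute acid in step 15.

**Step 4**
Reactants: 6 tert-butyl(dimethyl){[(2R)-2-methylpent-4-en-1-yl]oxy}silane
Product: 8 tert-butyl{[(2R)-5-iodo-2-methylpentyl]oxy}dimethylsilane, via alkylzirconocene chloride 7 (not isolated)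
Conditions: Cp2Zr(H)Cl, THF, rt; then I2, 0 °C
Reagents that add atoms: iodine, II
Why: Hydrozirconation–iodination: Cp2Zr(H)Cl adds to the terminal alkene with zirconium on the end carbon and iodine cleaves the C–Zr bond, which should give the primary iodide (C12) with C15 untouched.

**Step 5**
Reactants: 9 acenaphthoquinone
Product: 10 (1R,2S)-1,2-dimethyl-1,2-dihydroacenaphthylene-1,2-diol (cis meso mac diol)
Conditions: MeMgBr (2.5 equiv), THF, 0 °C → rt; aq NH4Cl; crystallisation of the cis isomer
Reagents that add atoms: methylmagnesium bromide, C[Mg]Br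
Why: Twofold Grignard 1,2-addition to a 1,2-diketone; only the cis (meso) diol, taken out by crystallisation, can bridge boron, and its bulk is the helper that the key step needs.

**Step 6**
Reactants: 11 2-(2-bromoethyl)-1,3-dioxolane
Product: 12 2-(but-3-yn-1-yl)-1,3-dioxolane
Conditions: lithium acetylide–ethylenediamine complex, DMSO, rt
Reagents that add atoms: lithium acetylide–ethylenediamine complex, [Li]C#C.NCCN
Why: SN2 alkylation of lithium acetylide by a primary bromide in a dipolar aprotic solvent, with the acetal (the future C4) inert to the base.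

**Step 7**
Reactants: 10 mac diol; 12 2-(but-3-yn-1-yl)-1,3-dioxolane
Product: 14 [(E)-4-(1,3-dioxolan-2-yl)but-1-en-1-yl]-B(mac), via borane HB(mac) 13 (not isolated)
Conditions: 10, BH3·SMe2, CH2Cl2, 0 °C → rt; then 12, Cp2Zr(H)Cl (10 mol %), Et3N (10 mol %), 60 °C
Reagents that add atoms: borane–dimethyl sulfide, C[S+](C)[BH3-]
Why: Dialkoxyborane formation from a 1,2-diol and BH3, followed by zirconium-catalysed syn-hydroboration of a terminal alkyne, should place boron on the end carbon (C11) and give the (E)-alkene whose geometry later fixes the C1/C11 relation.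

**Step 8**
Reactants: 15 2-chloro-5-methoxyphenol
Product: 16 2-chloro-5-methoxyphenyl trifluoromethanesulfonate
Conditions: Tf2O, pyridine, CH2Cl2, 0 °C
Reagents that add atoms: trifluoromethanesulfonic anhydride, O=S(=O)(OS(=O)(=O)C(F)(F)F)C(F)(F)F
Why: Triflation of a phenol, which turns C8a–O into the site of oxidative addition while the less reactive C8–Cl stays as blocking group and latent carboxyl group.

**Step 9**
Reactants: 8 tert-butyl{[(2R)-5-iodo-2-methylpentyl]oxy}dimethylsilane; 14 [(E)-4-(1,3-dioxolan-2-yl)but-1-en-1-yl]-B(mac); 16 2-chloro-5-methoxyphenyl trifluoromethanesulfonate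
Product: 19 (1S,11S,15R)-secondary boronate ArC1H[CH2CH2(1,3-dioxolan-2-yl)]–C11H[B(mac)]–(CH2)3–C15H(CH3)–CH2OTBS (Ar = 2-chloro-5-methoxyphenyl), via organolithium 17 (not isolated), via boron ate complex 18 (not isolated)
Conditions: 8, t-BuLi (2.0 equiv), Et2O, −78 °C; then 14, THF, −78 °C → rt; then 16, Pd(OAc)2 (3 mol %), (Sp,Sp)-MandyPhos (P-aryl = 4-MeO-3,5-Me2C6H2; 3.6 mol %), NaOTf (2 equiv), THF, 60 °C
Reagents that add atoms: none
Why: Iodine–lithium exchange gives 17, which adds to boron of 14 to give ate complex 18; oxidative addition of 16 to zerovalent palladium gives a cationic aryl complex of divalent palladium that binds the electron-rich C1=C11 bond and triggers a 1,2-metallate shift, in which C12 moves from boron to C11 anti to the metal while C1 becomes bonded to palladium, and reductive elimination with retention then forms C1–C8a. The closest known reaction type is the enantioselective three-component conjunctive cross-coupling of β-substituted alkenylboron ate complexes with aryl triflates, and it unites two boron-bound, formally nucleophilic carbons (C11 and C12) because the π-acidic metal reverses the polarity of C11. No ring is closed in this step. C1 and C11 are both new: their relative configuration follows from the stereospecific anti addition of aryl and alkyl across the (E)-alkene, and their absolute configuration from the alkene face that the chiral ferrocenyl bisphosphine lets palladium bind, with remote C15 expected to have no say. The step needs the metallate shift to win over direct Suzuki–Miyaura transfer of the alkenyl group and over β-hydride elimination at C1: the bulky mac diol slows transmetallation, the wide-bite-angle ligand speeds reductive elimination, NaOTf takes up the iodide that would block the cationic palladium, and C8–Cl is spared because the triflate adds faster.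

**Step 10**
Reactants: 19 (1S,11S,15R)-secondary boronate
Product: 21 (1S,11S,15R)-homologated primary boronate with C11–CH2–B(mac), via chloromethyl ate complex 20 (not isolated)
Conditions: BrCH2Cl (2.0 equiv), n-BuLi (1.8 equiv), THF, −78 °C; then rt
Reagents that add atoms: bromochloromethane, ClCBr
Why: Matteson homologation: LiCH2Cl made in the flask adds to boron at −78 °C and, on warming, C11 migrates with retention as chloride leaves, so the carbon that becomes the C11 methyl group takes the place of boron.

**Step 11**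
Reactants: 21 (1S,11S,15R)-homologated primary boronate
Product: 23 (1S,11S,15R)-acetal ArC1H[CH2CH2(1,3-dioxolan-2-yl)]–C11H(CH3)–(CH2)3–C15H(CH3)–CH2OTBS, via phenyl ate complex 22 (not isolated)
Conditions: PhLi (1.1 equiv), Et2O, 0 °C; evaporate; [Ir(dF(CF3)ppy)2(dtbbpy)]PF6 (2 mol %), PhSH (0.3 equiv), MeOH/acetone, blue LEDs, rt
Reagents that add atoms: none
Why: Photoredox radical protodeboronation of an aryl-activated boronate complex: single-electron oxidation of 22 releases the primary alkyl radical, which takes hydrogen from the thiol, and since the radical carbon is not stereogenic C11 is kept.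

**Step 12**
Reactants: 23 (1S,11S,15R)-acetal
Product: 24 (1S,11S,15R)-8-chloro-4-(2-hydroxyethoxy)-5-methoxytetralin bearing the C11–C16 side chain at C1 (both C4 epimers)
Conditions: SnCl4 (30 mol %), CH2Cl2, −78 → −40 °C
Reagents that add atoms: none
Why: Intramolecular Friedel–Crafts alkylation by an oxocarbenium ion: the Lewis acid opens the dioxolane and ring A attacks through C4a, ortho to the methoxy group and the only site that gives a six-membered ring B because C8 carries chlorine, while the C4 configuration is of no consequence since the next step erases it.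

**Step 13**
Reactants: 24 (1S,11S,15R)-8-chloro-4-(2-hydroxyethoxy)-5-methoxytetralin
Product: 25 (1S,4R,11S,15R)-8-chloro-5-methoxy-4-methyltetralin bearing the C11–C16 side chain at C1
Conditions: AlMe3 (4 equiv), CH2Cl2, −78 → 0 °C
Reagents that add atoms: trimethylaluminium, C[Al](C)C
Why: SN1-type benzylic methylation with AlMe3 as Lewis acid and methyl donor: the C4 cation is stabilised by the ortho methoxy group of ring A, the peri C8–Cl holds the C1 side chain pseudoaxial, and methyl should enter along the axial trajectory on the opposite face to give the trans-diaxial (1S,4R) half-chair, in which the new methyl group also avoids the C5 methoxy group.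

**Step 14**
Reactants: 25 (1S,4R,11S,15R)-8-chloro-5-methoxy-4-methyltetralin
Product: 27 (1S,4R,11S,15R)-5-methoxy-4-methyltetralin-8-carboxylic acid bearing the silylated side chain, via aryllithium 26 (not isolated)
Conditions: LiDBB (2.2 equiv), THF, −78 °C; CO2 (g), −78 °C → rt; cold 0.5 M HCl
Reagents that add atoms: carbon dioxide, O=C=O
Why: Reductive lithiation of an aryl chloride by an arene radical anion followed by carboxylation, in which small CO2 reaches the hindered C8 anion and no stereocentre is involved.

**Step 15**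
Reactants: 27 (1S,4R,11S,15R)-5-methoxy-4-methyltetralin-8-carboxylic acid
Product: 29 (1S,4R,11S,15R)-5-hydroxy-1-(16-hydroxy side chain)-4-methyltetralin-8-carboxylic acid, via disodium salt 28 (not isolated)
Conditions: EtSNa (6 equiv), DMF, 120 °C; then 1 M HCl, THF, rt
Reagents that add atoms: none
Why: Nucleophilic (SN2) demethylation of an aryl methyl ether by thiolate at the unhindered O–CH3 carbon, followed by acid hydrolysis of the primary TBS ether, neither of which touches a stereocentre.

**Step 16**
Reactants: 29 (1S,4R,11S,15R)-hydroxy acid; 30 4-methylpent-3-enoic acid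
Product: 31 target CNP0545998.1
Conditions: 30 (3 equiv), Novozym 435 (immobilised Candida antarctica lipase B), 4 Å MS, MTBE, 45 °C
Reagents that add atoms: none
Why: Lipase-catalysed esterification: the serine hydrolase is acylated by the unhindered aliphatic acid 30 and passes the acyl group to the primary aliphatic C16–OH, whereas the phenol and the hindered C8 benzoic acid are not accepted, and the neutral medium should keep the β,γ-double bond in place.

**Compound list**

1 | (4S)-4-benzyl-3-propanoyl-1,3-oxazolidin-2-one | CCC(=O)N1[C@@H](Cc2ccccc2)COC1=O | starting material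
2 | allyl iodide | C=CCI | starting material
3 | sodium (Z)-enolate of 1 | C/C=C(\[O-])N1[C@@H](Cc2ccccc2)COC1=O.[Na+] | intermediate
4 | (4S)-4-benzyl-3-[(2R)-2-methylpent-4-enoyl]-1,3-oxazolidin-2-one | C=CC[C@@H](C)C(=O)N1[C@@H](Cc2ccccc2)COC1=O | intermediate
5 | (2R)-2-methylpent-4-en-1-ol | C=CC[C@@H](C)CO | intermediate
6 | tert-butyl(dimethyl){[(2R)-2-methylpent-4-en-1-yl]oxy}silane | C=CC[C@@H](C)CO[Si](C)(C)C(C)(C)C | intermediate
7 | Cp2Zr(Cl)[(4R)-5-(tert-butyldimethylsilyloxy)-4-methylpentyl] | Cl[Zr](CCC[C@@H](C)CO[Si](C)(C)C(C)(C)C)(C1C=CC=C1)C1C=CC=C1 | intermediate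
8 | tert-butyl{[(2R)-5-iodo-2-methylpentyl]oxy}dimethylsilane | ICCC[C@@H](C)CO[Si](C)(C)C(C)(C)C | intermediate
9 | acenaphthoquinone | O=C1C(=O)c2cccc3cccc1c23 | starting material
10 | (1R,2S)-1,2-dimethyl-1,2-dihydroacenaphthylene-1,2-diol (cis, meso; mac diol) | C[C@@]1(O)[C@](C)(O)c2cccc3cccc1c32 | intermediate
11 | 2-(2-bromoethyl)-1,3-dioxolane | BrCCC1OCCO1 | starting material
12 | 2-(but-3-yn-1-yl)-1,3-dioxolane | C#CCCC1OCCO1 | intermediate
13 | HB(mac), cyclic dialkoxyborane of 10 | C[C@@]12OBO[C@]1(C)c1cccc3cccc2c31 | intermediate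
14 | [(E)-4-(1,3-dioxolan-2-yl)but-1-en-1-yl]-B(mac) | C[C@@]12OB(/C=C/CCC3OCCO3)O[C@]1(C)c1cccc3cccc2c31 | intermediate
15 | 2-chloro-5-methoxyphenol | COc1ccc(Cl)c(O)c1 | starting material
16 | 2-chloro-5-methoxyphenyl trifluoromethanesulfonate | COc1ccc(Cl)c(OS(=O)(=O)C(F)(F)F)c1 | intermediate
17 | (4R)-5-(tert-butyldimethylsilyloxy)-4-methylpentyllithium | [Li]CCC[C@@H](C)CO[Si](C)(C)C(C)(C)C | intermediate
18 | lithium alkyl(alkenyl)-B(mac) ate complex (configuration at boron open) | [Li+].C[C@@]12O[B-](CCC[C@@H](C)CO[Si](C)(C)C(C)(C)C)(/C=C/CCC3OCCO3)O[C@]1(C)c1cccc3cccc2c31 | intermediate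
19 | (1S,11S,15R)-secondary boronate, B(mac) on C11, aryl on C1 | C[C@@]12OB([C@@H](CCC[C@@H](C)CO[Si](C)(C)C(C)(C)C)[C@H](CCC3OCCO3)c3cc(OC)ccc3Cl)O[C@]1(C)c1cccc3cccc2c31 | intermediate
20 | lithium chloromethyl ate complex of 19 | [Li+].C[C@@]12O[B-](CCl)([C@@H](CCC[C@@H](C)CO[Si](C)(C)C(C)(C)C)[C@H](CCC3OCCO3)c3cc(OC)ccc3Cl)O[C@]1(C)c1cccc3cccc2c31 | intermediate
21 | (1S,11S,15R)-primary boronate, C11–CH2–B(mac) | C[C@@]12OB(C[C@@H](CCC[C@@H](C)CO[Si](C)(C)C(C)(C)C)[C@H](CCC3OCCO3)c3cc(OC)ccc3Cl)O[C@]1(C)c1cccc3cccc2c31 | intermediate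
22 | lithium phenyl ate complex of 21 | [Li+].C[C@@]12O[B-](c3ccccc3)(C[C@@H](CCC[C@@H](C)CO[Si](C)(C)C(C)(C)C)[C@H](CCC3OCCO3)c3cc(OC)ccc3Cl)O[C@]1(C)c1cccc3cccc2c31 | intermediate
23 | (1S,11S,15R)-acetal with C11–CH3 | CC(C)(C)[Si](C)(C)OC[C@H](C)CCC[C@H](C)[C@H](CCC1OCCO1)c1cc(OC)ccc1Cl | intermediate
24 | (1S,11S,15R)-8-chloro-4-(2-hydroxyethoxy)-5-methoxytetralin, C4 epimers | CC(C)(C)[Si](C)(C)OC[C@H](C)CCC[C@H](C)[C@@H]1CCC(OCCO)c2c(OC)ccc(Cl)c21 | intermediate
25 | (1S,4R,11S,15R)-8-chloro-5-methoxy-4-methyltetralin | CC(C)(C)[Si](C)(C)OC[C@H](C)CCC[C@H](C)[C@@H]1CC[C@@H](C)c2c(OC)ccc(Cl)c21 | intermediate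
26 | C8 aryllithium from 25 | CC(C)(C)[Si](C)(C)OC[C@H](C)CCC[C@H](C)[C@@H]1CC[C@@H](C)c2c(OC)ccc([Li])c21 | intermediate
27 | (1S,4R,11S,15R)-5-methoxy-4-methyltetralin-8-carboxylic acid, C16–OTBS | CC(C)(C)[Si](C)(C)OC[C@H](C)CCC[C@H](C)[C@@H]1CC[C@@H](C)c2c(OC)ccc(C(=O)O)c21 | intermediate
28 | disodium phenoxide carboxylate, C16–OTBS | CC(C)(C)[Si](C)(C)OC[C@H](C)CCC[C@H](C)[C@@H]1CC[C@@H](C)c2c([O-])ccc(C(=O)[O-])c21.[Na+].[Na+] | intermediate
29 | (1S,4R,11S,15R)-5-hydroxy-4-methyltetralin-8-carboxylic acid, C16–OH | OC[C@H](C)CCC[C@H](C)[C@@H]1CC[C@@H](C)c2c(O)ccc(C(=O)O)c21 | intermediate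
30 | 4-methylpent-3-enoic acid | CC(C)=CCC(=O)O | starting material
31 | CNP0545998.1 | CC(C)=CCC(=O)OC[C@H](C)CCC[C@H](C)[C@@H]1CC[C@@H](C)c2c(O)ccc(C(=O)O)c21 | target

**Total steps:** 16. **Longest linear sequence:** 12 (steps 1–4 and 9–16).

**Steps most likely to fail**

Step 9. Iodide carried in with the alkyllithium may poison the cationic palladium, the alkenyl group may transfer directly to palladium, or facial selectivity may erode. The fallback exchanges the roles of the two C11 substituents and makes the C11–C12 bond by a Zweifel olefination. It sets out from 12, 13, 16 and 6 and returns at 23, so steps 10 and 11 are not needed.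
- Rhodium-catalysed trans-hydroboration of 12 with 13 ([Rh(cod)Cl]2, P(i-Pr)3, Et3N) should give the (Z)-alkenylboronate F1.
- Halide-free MeLi, then 16 under the palladium conditions of step 9 but with the antipodal (Rp,Rp)-MandyPhos, should give by the same anti addition the methyl-bearing secondary boronate F2, with boron standing where C12 belongs.
- Ozonolysis of 6 (O3; PPh3) gives the aldehyde F3, and Takai olefination (CHI3, CrCl2) gives the (E)-vinyl iodide F4.
- Exchange of F4 with t-BuLi, addition to F2, then I2 and NaOMe joins C11 to C12 with retention at C11 to give the (Z)-alkene F5.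
- Diimide (2-nitrobenzenesulfonyl hydrazide, Et3N) saturates F5 to 23 without touching C8–Cl.

Step 13. The C4 cation may lose a proton from C3 faster than it captures methyl, or the two faces may be poorly differentiated. The fallback replaces the cation by a neutral ortho-quinone methide under basic conditions. It sets out from 24 and returns at 29.
- EtSNa in DMF frees the phenol F6.
- Excess MeMgBr in warm toluene lets the magnesium phenoxide expel the chelated glycolate. The quinone methide across C5, C4a and C4 then takes up methyl in a 1,4-addition, again axially and opposite the pseudoaxial C1 chain, to give the trans chlorophenol F7.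
- Deprotonation with n-BuLi, LiDBB, CO2 and an aqueous HCl work-up that also removes the silyl group lead to 29.

Step 11. Single-electron oxidation of the hindered primary boronate complex may be sluggish, or the radical chain may be unproductive. The fallback is a polar oxidation–reduction sequence that sets out from 21 and returns at 23.
- NaBO3·4H2O oxidises the C–B bond to the primary alcohol F8.
- TsCl and pyridine give the tosylate F9.
- LiEt3BH displaces the tosylate by hydride to give 23.

**Further compounds**

F1 | step 9 | [(Z)-4-(1,3-dioxolan-2-yl)but-1-en-1-yl]-B(mac) | C[C@@]12OB(/C=C\CCC3OCCO3)O[C@]1(C)c1cccc3cccc2c31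
F2 | step 9 | secondary boronate with CH3 on C11 and B(mac) in the place of C12 (1S, 11R by the CIP rules) | C[C@@]12OB([C@H](C)[C@H](CCC3OCCO3)c3cc(OC)ccc3Cl)O[C@]1(C)c1cccc3cccc2c31
F3 | step 9 | (3R)-4-(tert-butyldimethylsilyloxy)-3-methylbutanal | O=CC[C@@H](C)CO[Si](C)(C)C(C)(C)C
F4 | step 9 | tert-butyl{[(2R,4E)-5-iodo-2-methylpent-4-en-1-yl]oxy}dimethylsilane | I/C=C/C[C@@H](C)CO[Si](C)(C)C(C)(C)C
F5 | step 9 | (1S,11S,15R)-(12Z)-alkene | CC(C)(C)[Si](C)(C)OC[C@H](C)C/C=C\[C@H](C)[C@H](CCC1OCCO1)c1cc(OC)ccc1Cl
F6 | step 13 | (1S,11S,15R)-8-chloro-4-(2-hydroxyethoxy)tetralin-5-ol, C4 epimers | CC(C)(C)[Si](C)(C)OC[C@H](C)CCC[C@H](C)[C@@H]1CCC(OCCO)c2c(O)ccc(Cl)c21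
F7 | step 13 | (1S,4R,11S,15R)-8-chloro-4-methyltetralin-5-ol | CC(C)(C)[Si](C)(C)OC[C@H](C)CCC[C@H](C)[C@@H]1CC[C@@H](C)c2c(O)ccc(Cl)c21
F8 | step 11 | (1S,11S,15R)-primary alcohol, C11–CH2OH | CC(C)(C)[Si](C)(C)OC[C@H](C)CCC[C@H](CO)[C@H](CCC1OCCO1)c1cc(OC)ccc1Cl
F9 | step 11 | (1S,11S,15R)-tosylate, C11–CH2OTs | CC(C)(C)[Si](C)(C)OC[C@H](C)CCC[C@H](COS(=O)(=O)c1ccc(C)cc1)[C@H](CCC1OCCO1)c1cc(OC)ccc1Cl
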